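**Retrosynthetic overview**
- Remove three benzyl groups in a final hydrogenolysis, then cut the depside C(=O)–O bond. This gives a ring A acid (2,4-bis(benzyloxy)-6-pentylbenzoic acid) and a ring B phenol (benzyl 4-hydroxy-2-methoxy-6-pentylbenzoate).
- Both halves trace back to one resorcylate, methyl olivetolate. They differ only in the pattern of O-benzylation and O-methylation and in the ester exchange.
- Methyl olivetolate comes from bromination–dehydrobromination of methyl 2-hydroxy-4-oxo-6-pentylcyclohex-2-ene-1-carboxylate.
- Key C–C bond (C1–C6 of the future arene): intermolecular Michael addition of dimethyl malonate to (E)-non-3-en-2-one. An intramolecular Claisen ring closure follows in the same pot.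
- Ring order: the one carbocycle is built in step 1 and aromatised in step 2. The material is then divided into the ring A and ring B series, and no ring is formed later.

Assumption: the SMILES contains no stereocentre and no stereogenic double bond, so the target is achiral and needs no enantiocontrol. The transient stereocentres in 3, 4 and 5 are racemic and are erased in step 2.

**Step 1**
Reactants: 1 (E)-non-3-en-2-one; 2 dimethyl malonate
Product: 4 methyl 2-hydroxy-4-oxo-6-pentylcyclohex-2-ene-1-carboxylate, via Michael adduct 3 (not isolated)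
Conditions: NaOMe (1.2 equiv), MeOH, add 2 then 1, reflux, 4 h; then aq HCl to pH 3, 0 °C, filter
Reagents that add atoms: none
Why: The soft malonate anion adds 1,4 to the enone (intermolecular Michael addition), the methyl-ketone enolate of 3 then closes the six-membered ring on one ester (intramolecular Claisen, Dieckmann-type), and deprotonation of the acidic enolised dione product drives both equilibria.

**Step 2**
Reactants: 4 methyl 2-hydroxy-4-oxo-6-pentylcyclohex-2-ene-1-carboxylate
Product: 6 methyl 2,4-dihydroxy-6-pentylbenzoate (methyl olivetolate), via 3-bromo enolone 5 (not isolated)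
Conditions: Br2 (1.0 equiv), DMF, 0 °C, then 80 °C, 12 h
Reagents that add atoms: bromine, BrBr (its Br sits only in intermediate 5; none remains in 6)
Why: Electrophilic bromination of the enolised 1,3-dione, thermal loss of HBr and tautomerisation (bromination–dehydrobromination aromatisation) give the resorcylate, and staying at or below 80 °C protects the methyl ester from bromide dealkylation and decarboxylation.

**Step 3 (ring A series)**
Reactants: 6 methyl 2,4-dihydroxy-6-pentylbenzoate
Product: 7 methyl 2,4-bis(benzyloxy)-6-pentylbenzoate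
Conditions: BnBr (2.6 equiv), K2CO3 (4 equiv), DMF, 70 °C, 16 h
Reagents that add atoms: benzyl bromide, BrCc1ccccc1
Why: Williamson ether synthesis in which warm DMF with excess base and halide also alkylates the hydrogen-bonded 2-OH, while the hindered methyl ester is untouched.

**Step 4**
Reactants: 7 methyl 2,4-bis(benzyloxy)-6-pentylbenzoate
Product: 8 2,4-bis(benzyloxy)-6-pentylbenzoic acid
Conditions: KOH (10 equiv), DMSO/H2O 4:1, 100 °C, 16 h; then 2 M HCl, 0 °C
Reagents that add atoms: potassium hydroxide, [K+].[OH-] (the hydroxide oxygen becomes the acid OH)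
Why: Saponification of a di-ortho-substituted benzoate succeeds with poorly solvated hydroxide in hot aqueous DMSO, benzyl aryl ethers are inert to these conditions, and cold acidification avoids protodecarboxylation.

**Step 5 (ring B series)**
Reactants: 6 methyl 2,4-dihydroxy-6-pentylbenzoate
Product: 9 methyl 4-(benzyloxy)-2-hydroxy-6-pentylbenzoate
Conditions: BnBr (1.05 equiv), K2CO3 (1.2 equiv), acetone, reflux, 8 h
Reagents that add atoms: benzyl bromide, BrCc1ccccc1
Why: Regioselective Williamson etherification, because the 4-OH is free and more acidic while the 2-OH is locked in a hydrogen bond to the ester carbonyl, and any over-benzylated material is simply 7 and can be fed into step 4.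

**Step 6**
Reactants: 9 methyl 4-(benzyloxy)-2-hydroxy-6-pentylbenzoate
Product: 10 methyl 4-(benzyloxy)-2-methoxy-6-pentylbenzoate
Conditions: MeI (3 equiv), K2CO3 (3 equiv), DMF, 45 °C, 16 h
Reagents that add atoms: iodomethane, CI
Why: Williamson O-methylation of the only remaining phenol, where the polar aprotic solvent and excess MeI overcome the chelated and hindered character of the 2-OH.

**Step 7**
Reactants: 10 methyl 4-(benzyloxy)-2-methoxy-6-pentylbenzoate
Product: 11 4-(benzyloxy)-2-methoxy-6-pentylbenzoic acid
Conditions: KOH (10 equiv), DMSO/H2O 4:1, 100 °C, 16 h; then 2 M HCl, 0 °C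
Reagents that add atoms: potassium hydroxide, [K+].[OH-] (the hydroxide oxygen becomes the acid OH)
Why: Forcing saponification of the hindered ester as in step 4, with the aryl methyl and aryl benzyl ethers both stable to hydroxide.

**Step 8**
Reactants: 11 4-(benzyloxy)-2-methoxy-6-pentylbenzoic acid
Product: 12 4-hydroxy-2-methoxy-6-pentylbenzoic acid
Conditions: H2 (1 atm), 10% Pd/C, EtOAc, rt, 3 h; evaporate below 35 °C
Reagents that add atoms: none
Why: Catalytic hydrogenolysis cleaves the benzyl aryl ether under neutral room-temperature conditions that spare the methyl ether, the arene and the decarboxylation-prone acid.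

**Step 9**
Reactants: 12 4-hydroxy-2-methoxy-6-pentylbenzoic acid
Product: 13 benzyl 4-hydroxy-2-methoxy-6-pentylbenzoate
Conditions: BnBr (1.05 equiv), KHCO3 (1.3 equiv), DMF, rt, 16 h
Reagents that add atoms: benzyl bromide, BrCc1ccccc1
Why: Chemoselective SN2 alkylation of the carboxylate, since KHCO3 deprotonates the acid (pKa about 4) but not the phenol (pKa about 9), and attack at the benzylic carbon is unaffected by crowding at the carbonyl.

**Step 10**
Reactants: 8 2,4-bis(benzyloxy)-6-pentylbenzoic acid; 13 benzyl 4-hydroxy-2-methoxy-6-pentylbenzoate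
Product: 15 benzyl 4-{[2,4-bis(benzyloxy)-6-pentylbenzoyl]oxy}-2-methoxy-6-pentylbenzoate, via mixed trifluoroacetic anhydride 14 (not isolated)
Conditions: (CF3CO)2O (4 equiv), dry toluene, 0 °C to rt, 4 h; aq NaHCO3 wash
Reagents that add atoms: trifluoroacetic anhydride, O=C(OC(=O)C(F)(F)F)C(F)(F)F (its CF3CO group sits only in intermediate 14; none remains in 15)
Why: Mixed-anhydride esterification in which the electron-rich anhydride 14 ionises towards a linear, alkoxy-stabilised acylium ion that escapes the di-ortho hindrance and O-acylates the only free OH of 13.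

**Step 11**
Reactants: 15 benzyl 4-{[2,4-bis(benzyloxy)-6-pentylbenzoyl]oxy}-2-methoxy-6-pentylbenzoate
Product: 16 4-[(2,4-dihydroxy-6-pentylbenzoyl)oxy]-2-methoxy-6-pentylbenzoic acid (target)
Conditions: H2 (1 atm), 10% Pd/C, EtOAc, rt, 4 h; filter, crystallise
Reagents that add atoms: none
Why: Global catalytic hydrogenolysis removes the two benzyl ethers and the benzyl ester at once in a neutral, non-nucleophilic solvent, so the base- and alcohol-sensitive depside ester and the methyl ether survive.

**Compound list**
1 | (E)-non-3-en-2-one | CCCCC/C=C/C(C)=O | starting material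
2 | dimethyl malonate | COC(=O)CC(=O)OC | starting material
3 | dimethyl 2-(2-oxononan-4-yl)propanedioate (racemic, not isolated) | CCCCCC(CC(C)=O)C(C(=O)OC)C(=O)OC | intermediate
4 | methyl 2-hydroxy-4-oxo-6-pentylcyclohex-2-ene-1-carboxylate (racemic, epimerisable at C1) | CCCCCC1CC(=O)C=C(O)C1C(=O)OC | intermediate
5 | methyl 3-bromo-2-hydroxy-4-oxo-6-pentylcyclohex-2-ene-1-carboxylate (racemic, not isolated) | CCCCCC1CC(=O)C(Br)=C(O)C1C(=O)OC | intermediate
6 | methyl 2,4-dihydroxy-6-pentylbenzoate (methyl olivetolate) | CCCCCc1cc(O)cc(O)c1C(=O)OC | intermediate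
7 | methyl 2,4-bis(benzyloxy)-6-pentylbenzoate | CCCCCc1cc(OCc2ccccc2)cc(OCc2ccccc2)c1C(=O)OC | intermediate
8 | 2,4-bis(benzyloxy)-6-pentylbenzoic acid | CCCCCc1cc(OCc2ccccc2)cc(OCc2ccccc2)c1C(=O)O | intermediate
9 | methyl 4-(benzyloxy)-2-hydroxy-6-pentylbenzoate | CCCCCc1cc(OCc2ccccc2)cc(O)c1C(=O)OC | intermediate
10 | methyl 4-(benzyloxy)-2-methoxy-6-pentylbenzoate | CCCCCc1cc(OCc2ccccc2)cc(OC)c1C(=O)OC | intermediate
11 | 4-(benzyloxy)-2-methoxy-6-pentylbenzoic acid | CCCCCc1cc(OCc2ccccc2)cc(OC)c1C(=O)O | intermediate
12 | 4-hydroxy-2-methoxy-6-pentylbenzoic acid | CCCCCc1cc(O)cc(OC)c1C(=O)O | intermediate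
13 | benzyl 4-hydroxy-2-methoxy-6-pentylbenzoate | CCCCCc1cc(O)cc(OC)c1C(=O)OCc1ccccc1 | intermediate
14 | 2,4-bis(benzyloxy)-6-pentylbenzoic trifluoroacetic anhydride (not isolated) | CCCCCc1cc(OCc2ccccc2)cc(OCc2ccccc2)c1C(=O)OC(=O)C(F)(F)F | intermediate
15 | benzyl 4-{[2,4-bis(benzyloxy)-6-pentylbenzoyl]oxy}-2-methoxy-6-pentylbenzoate | CCCCCc1cc(OCc2ccccc2)cc(OCc2ccccc2)c1C(=O)Oc1cc(CCCCC)c(C(=O)OCc2ccccc2)c(OC)c1 | intermediate
16 | 4-[(2,4-dihydroxy-6-pentylbenzoyl)oxy]-2-methoxy-6-pentylbenzoic acid | CCCCCc1cc(O)cc(O)c1C(=O)Oc1cc(CCCCC)c(C(=O)O)c(OC)c1 | target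

**Step count**
- Total steps: 11.
- Longest linear sequence: 9 steps (1, 2, 5, 6, 7, 8, 9, 10, 11).

**Three steps most likely to fail**

**Step 2 (aromatisation).** The risks are nuclear over-bromination and partial ester loss to olivetol. The fallback sets out from 4 and comes back at 6, and it makes over-bromination the intended outcome. Compound 4 is treated with excess Br2 (3.1 equiv) in AcOH at rt to 50 °C. This aromatises and brominates exhaustively to crystalline methyl 3,5-dibromo-2,4-dihydroxy-6-pentylbenzoate F1. Both aryl bromides are then removed by hydrogenolysis (H2, 10% Pd/C, NaOAc, MeOH, rt) to give 6.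

**Step 7 (hydrolysis of the di-ortho-substituted ester).** The risks are incomplete conversion, or decarboxylation if the reaction is forced. The fallback sets out from 10 and comes back at 11, and it replaces attack at the crowded carbonyl by a redox detour.
- LiAlH4 in THF at reflux gives [4-(benzyloxy)-2-methoxy-6-pentylphenyl]methanol F2.
- MnO2 in CH2Cl2 oxidises this benzylic alcohol to 4-(benzyloxy)-2-methoxy-6-pentylbenzaldehyde F3.
- Pinnick oxidation (NaClO2, NaH2PO4, 2-methylbut-2-ene, t-BuOH/H2O, rt) gives acid 11. The alkene scavenger suppresses ring chlorination.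

**Step 10 (hindered depside coupling).** The risks are low conversion, C-acylation of the electron-rich phenol, and acid-induced debenzylation. The fallback sets out from 8 and 13 and comes back at 15. It swaps the acidic in situ acylium route for a two-stage, base-mediated O-acylation.
- Acid 8 with (COCl)2 and catalytic DMF in CH2Cl2 (0 °C to rt) gives 2,4-bis(benzyloxy)-6-pentylbenzoyl chloride F4, which is freed of volatiles.
- Phenol 13 is deprotonated separately with NaH in THF at 0 °C to sodium 4-[(benzyloxy)carbonyl]-3-methoxy-5-pentylphenolate F5.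
- Combining the two in THF (0 °C to rt) gives 15.

**Further compounds**
F1 | step 2 | methyl 3,5-dibromo-2,4-dihydroxy-6-pentylbenzoate | CCCCCc1c(Br)c(O)c(Br)c(O)c1C(=O)OC
F2 | step 7 | [4-(benzyloxy)-2-methoxy-6-pentylphenyl]methanol | CCCCCc1cc(OCc2ccccc2)cc(OC)c1CO
F3 | step 7 | 4-(benzyloxy)-2-methoxy-6-pentylbenzaldehyde | CCCCCc1cc(OCc2ccccc2)cc(OC)c1C=O
F4 | step 10 | 2,4-bis(benzyloxy)-6-pentylbenzoyl chloride | CCCCCc1cc(OCc2ccccc2)cc(OCc2ccccc2)c1C(=O)Cl
F5 | step 10 | sodium 4-[(benzyloxy)carbonyl]-3-methoxy-5-pentylphenolate | [Na+].CCCCCc1cc([O-])cc(OC)c1C(=O)OCc1ccccc1
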